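**Retrosynthetic overview**
- Target 18 ⇐ bis-silyl lactone 17 (desilylation) ⇐ lactol 16 (allylic lactol oxidation) ⇐ methyl acetal 15 (hydrolysis).
- 15 ⇐ enal 13 + (E)-1-methoxybuta-1,3-diene 14. The only ring of the target is closed here, by a catalyst-controlled carbonyl [4+2] that forms C5–C6 and O1–C2, sets C6 and delivers C3=C4.
- 13 ⇐ homoallyl acetate 11 + crotonaldehyde 12 by cross-metathesis (C1'=C2').
- 11 ⇐ 3-phenylpropanal 1 by three catalytic asymmetric allylations (C8', then C6' syn, then C4' anti), with silylation and ozonolysis between them.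
- Feature on which the plan rests: the 5,6-dihydro-2H-pyran-2-one ring O1–C2(=O)–C3=C4–C5–C6, whose single stereocentre C6 carries the (E)-C1'=C2' chain. It is an aldehyde (C6, O1) joined to a four-carbon 1-oxygenated diene (C2–C5).

Key step: step 10

Locants used: lactone O1, C2(=O), C3=C4, C5, C6; chain C1'=C2', C3', C4'(OAc), C5', C6'(OH), C7', C8'(OH), C9', C10', phenyl. The target is 6S,4'R,6'R,8'R, with C6'/C8' syn and C4'/C6' anti.

Catalyst of step 10: CrCl(L), trivalent chromium, L = the dianionic tridentate imine of (1S,2R)-cis-1-aminoindan-2-ol with 3-(1-adamantyl)-2-hydroxy-5-methylbenzaldehyde.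

Assumption: the catalyst is taken to select the same carbonyl face of enal 13 as it does with saturated aldehydes, which points to the (1S,2R) ligand for 6S; if the sense were reversed, the (1R,2S) ligand would be used with nothing else changed.

**Route**

Step 1
Reactants: 1 3-phenylpropanal
Product: 2 (R)-1-phenylhex-5-en-3-ol
Conditions: (S)-BINOL (10 mol %), Ti(OiPr)4 (10 mol %), 4 Å MS, CH2Cl2; allylSnBu3 (1.2 equiv), −20 °C, 70 h; aq. NaHCO3
Reagents that add atoms: allyltributylstannane, C=CC[Sn](CCCC)(CCCC)CCCC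
Why: Keck asymmetric allylation, in which the (S)-BINOL titanium Lewis acid directs allyl transfer to the Si face of the aldehyde and so should give the (R)-carbinol that becomes C8'.

Step 2
Reactants: 2 (R)-1-phenylhex-5-en-3-ol
Product: 3 (R)-tert-butyldimethyl[(1-phenylhex-5-en-3-yl)oxy]silane
Conditions: TBSCl (1.2 equiv), imidazole (2.5 equiv), DMF, rt
Reagents that add atoms: tert-butyldimethylsilyl chloride, CC(C)(C)[Si](C)(C)Cl
Why: Imidazole-assisted silylation of a secondary alcohol, which touches no stereocentre.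

Step 3
Reactants: 3 (R)-tert-butyldimethyl[(1-phenylhex-5-en-3-yl)oxy]silane
Product: 5 (R)-3-(tert-butyldimethylsilyloxy)-5-phenylpentanal, via the 1,2,4-trioxolane ozonide 4 (not isolated)
Conditions: O3, CH2Cl2, −78 °C, stopped at first excess; PPh3, −78 °C → rt
Reagents that add atoms: ozone, [O-][O+]=O
Why: Ozonolysis with reductive work-up, the terminal alkene giving the secondary ozonide that PPh3 reduces to the aldehyde, while the silyl ether and the arene are left alone at −78 °C and the β-stereocentre cannot enolise.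

Step 4
Reactants: 5 (R)-3-(tert-butyldimethylsilyloxy)-5-phenylpentanal
Product: 6 (4S,6R)-6-(tert-butyldimethylsilyloxy)-8-phenyloct-1-en-4-ol
Conditions: (S)-BINOL (10 mol %), Ti(OiPr)4 (10 mol %), 4 Å MS, CH2Cl2; allylSnBu3 (1.5 equiv), −20 °C, 72 h; aq. NaHCO3
Reagents that add atoms: allyltributylstannane, C=CC[Sn](CCCC)(CCCC)CCCC
Why: Keck asymmetric allylation with the same (S)-BINOL catalyst, whose Si-face delivery should override the weak bias of the β-silyloxy centre and set C6' syn to C8' (4S in 6).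

Step 5
Reactants: 6 (4S,6R)-6-(tert-butyldimethylsilyloxy)-8-phenyloct-1-en-4-ol
Product: 7 (4S,6R)-4,6-bis(tert-butyldimethylsilyloxy)-8-phenyloct-1-ene
Conditions: TBSCl (1.5 equiv), imidazole (3 equiv), DMF, rt
Reagents that add atoms: tert-butyldimethylsilyl chloride, CC(C)(C)[Si](C)(C)Cl
Why: Standard silylation of the secondary alcohol, which protects the future C6' hydroxyl with the same group as C8' so that both leave together at the end.

Step 6
Reactants: 7 (4S,6R)-4,6-bis(tert-butyldimethylsilyloxy)-8-phenyloct-1-ene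
Product: 9 (3R,5R)-3,5-bis(tert-butyldimethylsilyloxy)-7-phenylheptanal, via the 1,2,4-trioxolane ozonide 8 (not isolated)
Conditions: O3, CH2Cl2, −78 °C, stopped at first excess; PPh3, −78 °C → rt
Reagents that add atoms: ozone, [O-][O+]=O
Why: Ozonolysis with reductive work-up as in step 3, giving a β,δ-bis-silyloxy aldehyde that is used at once to avoid β-elimination.

Step 7
Reactants: 9 (3R,5R)-3,5-bis(tert-butyldimethylsilyloxy)-7-phenylheptanal
Product: 10 (4R,6S,8R)-6,8-bis(tert-butyldimethylsilyloxy)-10-phenyldec-1-en-4-ol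
Conditions: (R)-BINOL (10 mol %), Ti(OiPr)4 (10 mol %), 4 Å MS, CH2Cl2; allylSnBu3 (1.5 equiv), −20 °C, 72 h; aq. NaHCO3
Reagents that add atoms: allyltributylstannane, C=CC[Sn](CCCC)(CCCC)CCCC
Why: Keck asymmetric allylation with the enantiomeric (R)-BINOL catalyst, whose Re-face delivery should set C4' (4R) 1,3-anti to C6', the sense that the β-silyloxy group also weakly favours in an open transition state.

Step 8
Reactants: 10 (4R,6S,8R)-6,8-bis(tert-butyldimethylsilyloxy)-10-phenyldec-1-en-4-ol
Product: 11 (4R,6S,8R)-6,8-bis(tert-butyldimethylsilyloxy)-10-phenyldec-1-en-4-yl acetate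
Conditions: Ac2O, pyridine, DMAP (cat.), CH2Cl2, 0 °C → rt
Reagents that add atoms: acetic anhydride, CC(=O)OC(C)=O
Why: DMAP-catalysed acylation of the secondary alcohol with retention at C4', which installs the acetate of the target before any other hydroxyl is free.

Step 9
Reactants: 11 (4R,6S,8R)-6,8-bis(tert-butyldimethylsilyloxy)-10-phenyldec-1-en-4-yl acetate; 12 crotonaldehyde
Product: 13 (2E,5R,7S,9R)-7,9-bis(tert-butyldimethylsilyloxy)-1-oxo-11-phenylundec-2-en-5-yl acetate
Conditions: second-generation Hoveyda–Grubbs catalyst RuCl2(SIMes)(=CH-C6H4-2-OiPr) (5 mol %), crotonaldehyde (5 equiv), CH2Cl2, 40 °C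
Reagents that add atoms: none
Why: Olefin cross-metathesis of a terminal alkene with an electron-poor enal partner used in excess, which suppresses homodimer and should give the thermodynamically preferred (E)-enal with loss of propene.

Step 10
Reactants: 13 (2E,5R,7S,9R)-7,9-bis(tert-butyldimethylsilyloxy)-1-oxo-11-phenylundec-2-en-5-yl acetate; 14 (E)-1-methoxybuta-1,3-diene
Product: 15 (1E,4R,6S,8R)-6,8-bis(tert-butyldimethylsilyloxy)-1-[(2S,6R)-6-methoxy-3,6-dihydro-2H-pyran-2-yl]-10-phenyldec-1-en-4-yl acetate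
Conditions: CrCl(L) (10 mol %), powdered 4 Å MS, (E)-1-methoxybuta-1,3-diene (4 equiv) as the only solvent, rt, 48–72 h
Reagents that add atoms: none
Why: The trivalent chromium centre binds the aldehyde oxygen of 13 and the diene adds through a concerted but asynchronous endo [4+2] transition state in which C5–C6 bonding (diene terminus to carbonyl carbon) runs ahead of O1–C2 bonding; the closest known reaction type is the chromium Schiff-base-catalysed hetero-Diels–Alder reaction of aldehydes with 1-alkoxybutadienes. The ring O1, C2–C6 closes by intermolecular cycloaddition, both ring bonds forming in one event, and C3=C4 is left in place at the acetal oxidation level. C6 (S in the lactone locants) is set by the catalyst, which is expected to expose the Si face of the carbonyl independently of the remote C4' centre, while the acetal carbon C2 (R) follows from the endo approach, giving the 2,6-cis acetal, and is erased in step 12. The step needs the carbonyl to react as the two-atom partner, not the enal C=C and not the enal as an oxadiene, and it needs one regiochemistry: the oxygen-bound Lewis acid activates C=O for attack at carbon, and the methoxy donor makes the unsubstituted diene terminus the nucleophile so that oxygen ends on the acetal carbon. Because conjugated aldehydes are among the slower substrates, the diene is used in excess without other solvent over sieves; the acetate and silyl ethers should not compete for the catalyst.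

Step 11
Reactants: 15 (1E,4R,6S,8R)-6,8-bis(tert-butyldimethylsilyloxy)-1-[(2S,6R)-6-methoxy-3,6-dihydro-2H-pyran-2-yl]-10-phenyldec-1-en-4-yl acetate
Product: 16 (1E,4R,6S,8R)-6,8-bis(tert-butyldimethylsilyloxy)-1-[(2S)-6-hydroxy-3,6-dihydro-2H-pyran-2-yl]-10-phenyldec-1-en-4-yl acetate
Conditions: PPTS (0.2 equiv), acetone/H2O 10:1, rt
Reagents that add atoms: water, O
Why: Acid-catalysed hydrolysis of the allylic methyl acetal through the conjugated oxocarbenium ion, mild enough to leave the acetate, the silyl ethers and the C6–O1 bond intact; the lactol forms as an anomer mixture, which is of no consequence.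

Step 12
Reactants: 16 (1E,4R,6S,8R)-6,8-bis(tert-butyldimethylsilyloxy)-1-[(2S)-6-hydroxy-3,6-dihydro-2H-pyran-2-yl]-10-phenyldec-1-en-4-yl acetate
Product: 17 (1E,4R,6S,8R)-6,8-bis(tert-butyldimethylsilyloxy)-1-[(2S)-6-oxo-3,6-dihydro-2H-pyran-2-yl]-10-phenyldec-1-en-4-yl acetate
Conditions: activated MnO2 (20 equiv), CH2Cl2, rt
Reagents that add atoms: none
Why: MnO2 oxidation of an allylic lactol to the α,β-unsaturated δ-lactone, selective for the allylic carbinol so that no other function and no stereocentre is touched.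

Step 13
Reactants: 17 (1E,4R,6S,8R)-6,8-bis(tert-butyldimethylsilyloxy)-1-[(2S)-6-oxo-3,6-dihydro-2H-pyran-2-yl]-10-phenyldec-1-en-4-yl acetate
Product: 18 (1E,4R,6R,8R)-6,8-dihydroxy-1-[(2S)-6-oxo-3,6-dihydro-2H-pyran-2-yl]-10-phenyldec-1-en-4-yl acetate
Conditions: HF·pyridine, pyridine, THF, 0 °C → rt
Reagents that add atoms: none
Why: Fluoride-mediated cleavage of both secondary silyl ethers under buffered, weakly acidic conditions, chosen to avoid acetyl migration from C4' to C6' and opening of the lactone, which gives the target.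

**Compound list**

1 | 3-phenylpropanal | O=CCCc1ccccc1 | starting material
2 | (R)-1-phenylhex-5-en-3-ol | C=CC[C@H](O)CCc1ccccc1 | intermediate
3 | (R)-tert-butyldimethyl[(1-phenylhex-5-en-3-yl)oxy]silane | C=CC[C@H](O[Si](C)(C)C(C)(C)C)CCc1ccccc1 | intermediate
4 | 3-[(2R)-2-(tert-butyldimethylsilyloxy)-4-phenylbutyl]-1,2,4-trioxolane (ozonide, mixture at the ring carbon) | C1OC(C[C@H](O[Si](C)(C)C(C)(C)C)CCc2ccccc2)OO1 | intermediate (not isolated)
5 | (R)-3-(tert-butyldimethylsilyloxy)-5-phenylpentanal | O=CC[C@H](O[Si](C)(C)C(C)(C)C)CCc1ccccc1 | intermediate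
6 | (4S,6R)-6-(tert-butyldimethylsilyloxy)-8-phenyloct-1-en-4-ol | C=CC[C@H](O)C[C@H](O[Si](C)(C)C(C)(C)C)CCc1ccccc1 | intermediate
7 | (4S,6R)-4,6-bis(tert-butyldimethylsilyloxy)-8-phenyloct-1-ene | C=CC[C@H](O[Si](C)(C)C(C)(C)C)C[C@H](O[Si](C)(C)C(C)(C)C)CCc1ccccc1 | intermediate
8 | 3-[(2R,4R)-2,4-bis(tert-butyldimethylsilyloxy)-6-phenylhexyl]-1,2,4-trioxolane (ozonide, mixture at the ring carbon) | C1OC(C[C@H](O[Si](C)(C)C(C)(C)C)C[C@H](O[Si](C)(C)C(C)(C)C)CCc2ccccc2)OO1 | intermediate (not isolated)
9 | (3R,5R)-3,5-bis(tert-butyldimethylsilyloxy)-7-phenylheptanal | O=CC[C@H](O[Si](C)(C)C(C)(C)C)C[C@H](O[Si](C)(C)C(C)(C)C)CCc1ccccc1 | intermediate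
10 | (4R,6S,8R)-6,8-bis(tert-butyldimethylsilyloxy)-10-phenyldec-1-en-4-ol | C=CC[C@@H](O)C[C@H](O[Si](C)(C)C(C)(C)C)C[C@H](O[Si](C)(C)C(C)(C)C)CCc1ccccc1 | intermediate
11 | (4R,6S,8R)-6,8-bis(tert-butyldimethylsilyloxy)-10-phenyldec-1-en-4-yl acetate | C=CC[C@@H](OC(C)=O)C[C@H](O[Si](C)(C)C(C)(C)C)C[C@H](O[Si](C)(C)C(C)(C)C)CCc1ccccc1 | intermediate
12 | crotonaldehyde, (E)-but-2-enal | C/C=C/C=O | starting material
13 | (2E,5R,7S,9R)-7,9-bis(tert-butyldimethylsilyloxy)-1-oxo-11-phenylundec-2-en-5-yl acetate | O=C/C=C/C[C@@H](OC(C)=O)C[C@H](O[Si](C)(C)C(C)(C)C)C[C@H](O[Si](C)(C)C(C)(C)C)CCc1ccccc1 | intermediate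
14 | (E)-1-methoxybuta-1,3-diene | CO/C=C/C=C | starting material
15 | (1E,4R,6S,8R)-6,8-bis(tert-butyldimethylsilyloxy)-1-[(2S,6R)-6-methoxy-3,6-dihydro-2H-pyran-2-yl]-10-phenyldec-1-en-4-yl acetate (2,6-cis acetal) | CC(=O)O[C@H](C/C=C/[C@@H]1CC=C[C@H](OC)O1)C[C@H](O[Si](C)(C)C(C)(C)C)C[C@H](O[Si](C)(C)C(C)(C)C)CCc1ccccc1 | intermediate
16 | (1E,4R,6S,8R)-6,8-bis(tert-butyldimethylsilyloxy)-1-[(2S)-6-hydroxy-3,6-dihydro-2H-pyran-2-yl]-10-phenyldec-1-en-4-yl acetate (anomer mixture) | CC(=O)O[C@H](C/C=C/[C@@H]1CC=CC(O)O1)C[C@H](O[Si](C)(C)C(C)(C)C)C[C@H](O[Si](C)(C)C(C)(C)C)CCc1ccccc1 | intermediate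
17 | (1E,4R,6S,8R)-6,8-bis(tert-butyldimethylsilyloxy)-1-[(2S)-6-oxo-3,6-dihydro-2H-pyran-2-yl]-10-phenyldec-1-en-4-yl acetate | CC(=O)O[C@H](C/C=C/[C@@H]1CC=CC(=O)O1)C[C@H](O[Si](C)(C)C(C)(C)C)C[C@H](O[Si](C)(C)C(C)(C)C)CCc1ccccc1 | intermediate
18 | (1E,4R,6R,8R)-6,8-dihydroxy-1-[(2S)-6-oxo-3,6-dihydro-2H-pyran-2-yl]-10-phenyldec-1-en-4-yl acetate | CC(=O)O[C@H](C/C=C/[C@@H]1CC=CC(=O)O1)C[C@H](O)C[C@H](O)CCc1ccccc1 | target

**Step count**
Total: 13 steps. Longest linear sequence: 13 steps (1 → 18); 12 and 14 are purchased.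

**Steps most likely to fail**

1. Step 10. The conjugated carbonyl may be too weak a heterodienophile for useful conversion, the enal may be diverted into reaction as an oxadiene with the enol-ether bond of the diene, or facial selectivity may erode. Fallback, sets out from 13 and comes back at 17: Keck asymmetric allylation of the enal carbonyl ((S)-BINOL, Ti(OiPr)4, allylSnBu3, Si-face delivery) would give the dienol (4S,5E,8R,10S,12R)-10,12-bis(tert-butyldimethylsilyloxy)-4-hydroxy-14-phenyltetradeca-1,5-dien-8-yl acetate F1. Acryloyl chloride and iPr2NEt in CH2Cl2 would then give the acrylate (4S,5E,8R,10S,12R)-8-acetoxy-10,12-bis(tert-butyldimethylsilyloxy)-14-phenyltetradeca-1,5-dien-4-yl acrylate F2. Ring-closing metathesis with the second-generation Grubbs catalyst RuCl2(SIMes)(PCy3)(=CHPh) in dilute CH2Cl2 at 40 °C would close C3=C4 and give 17, so steps 10 to 12 are bypassed.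

2. Step 7. Catalyst control over the hindered β,δ-bis-silyloxy aldehyde may be insufficient, giving a mixture of C4' epimers, or allyl transfer may be slow enough for β-elimination to compete. Fallback, sets out from 9 and comes back at 11: the allylation is run with (S)-BINOL, the pairing already used in step 4, to give the all-syn alcohol (4S,6S,8R)-6,8-bis(tert-butyldimethylsilyloxy)-10-phenyldec-1-en-4-ol F3. Mitsunobu esterification with acetic acid (PPh3, DIAD, toluene, 0 °C → rt) would then invert C4' and install the acetate in one operation, giving 11 and bypassing 10.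

3. Step 11. Acid may open the allylic lactol to the hydroxy-enal, followed by dehydration to a polyenal or ionisation at C6 with loss of configuration. Fallback, sets out from 15 and comes back at 17: direct Jones oxidation (CrO3, H2SO4, acetone, 0 °C), a known one-flask conversion of 2-alkoxy-5,6-dihydro-2H-pyrans into the unsaturated lactones, would give 17 without the lactol accumulating. It makes no compound outside the list (F0).

**Further compounds**

F1 | step 10 | (4S,5E,8R,10S,12R)-10,12-bis(tert-butyldimethylsilyloxy)-4-hydroxy-14-phenyltetradeca-1,5-dien-8-yl acetate | CC(=O)O[C@H](C/C=C/[C@@H](O)CC=C)C[C@H](O[Si](C)(C)C(C)(C)C)C[C@H](O[Si](C)(C)C(C)(C)C)CCc1ccccc1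
F2 | step 10 | (4S,5E,8R,10S,12R)-8-acetoxy-10,12-bis(tert-butyldimethylsilyloxy)-14-phenyltetradeca-1,5-dien-4-yl acrylate | CC(=O)O[C@H](C/C=C/[C@@H](OC(=O)C=C)CC=C)C[C@H](O[Si](C)(C)C(C)(C)C)C[C@H](O[Si](C)(C)C(C)(C)C)CCc1ccccc1
F3 | step 7 | (4S,6S,8R)-6,8-bis(tert-butyldimethylsilyloxy)-10-phenyldec-1-en-4-ol | C=CC[C@H](O)C[C@H](O[Si](C)(C)C(C)(C)C)C[C@H](O[Si](C)(C)C(C)(C)C)CCc1ccccc1
F0 | step 11 | none | none
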